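**Retrosynthetic overview**
- Last bonds: the ester C–O between the right-half acrylic acid and the CH2 of a left-half spiro-epoxide (cobalt-salen-catalysed carboxylate opening), then enal to acid and desilylation.
- Right half: acrylic acid from a vinyl iodide by palladium carbonylation; iodide from syn-hydrostannation of a skipped enyne; the enyne and the cis relationship on ring C from a Pd/Cu-catalysed anti-SN2' alkynylation of a spiro vinyl epoxide made from (S)-cryptone.
- Left half: ring B (oxepinone) by ring-closing metathesis of a 2-(hydroxymethyl)allyl ester onto a vinyl group; ring A substituents from (R)-cryptone by vinyl conjugate addition/formaldehyde trapping, then Corey–Chaykovsky epoxidation.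
- Both cryptone enantiomers: organocatalytic Michael addition of 3-methylbutanal to methyl vinyl ketone, then aldol condensation.
- Ring order: rings A and C first (as cyclohexenones), ring B closed on the left half before the union.

Assumption: compounds that deliver skeleton carbons are numbered as starting materials; silylating agents, trimethylsulfonium iodide, CO, tin hydride and oxidants are treated as reagents. Ring A is the left cyclohexane, ring B the lactone, ring C the right cyclohexene.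

**Route**

Step 1
Reactants: 1 3-methylbutanal; 2 but-3-en-2-one
Product: 3 (2R)-5-oxo-2-(propan-2-yl)hexanal
Conditions: (R)-2-[methoxy(diphenyl)methyl]pyrrolidine (5 mol %), ethyl 3,4-dihydroxybenzoate (20 mol %), neat, 4 °C
Reagents that add atoms: none
Why: Enamine-catalysed Michael addition in which the diphenylmethyl ether group of the (R)-catalyst shields one face of the (E)-enamine, so the enone adds to the open face and sets C2 as R (sense from the usual diarylprolinol ether model, to be confirmed by the rotation of 4).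

Step 2
Reactants: 3 (2R)-5-oxo-2-(propan-2-yl)hexanal
Product: 4 (4R)-4-(propan-2-yl)cyclohex-2-en-1-one
Conditions: LiOH (0.3 equiv), i-PrOH, 23 °C
Reagents that add atoms: none
Why: Intramolecular aldol condensation (methyl ketone enolate onto the aldehyde, then dehydration) closes ring A under mild hydroxide conditions that leave the stereocentre intact.

Step 3
Reactants: 4 (4R)-4-(propan-2-yl)cyclohex-2-en-1-one; 5 vinylmagnesium bromide; 6 formaldehyde
Product: 8 (2R,3R,4R)-3-ethenyl-2-(hydroxymethyl)-4-(propan-2-yl)cyclohexan-1-one, via bromomagnesium enolate 7 (not isolated)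
Conditions: 5 (1.5 equiv), CuBr·SMe2 (20 mol %), THF, −78 → −40 °C; then 6 (monomeric, THF, 5 equiv), −78 → −40 °C; aq. NH4Cl
Reagents that add atoms: none
Why: Tandem copper-catalysed conjugate addition–aldol in which the vinyl group adds anti to the neighbouring isopropyl group and formaldehyde then attacks the regiodefined enolate anti to the new vinyl group, giving the all-trans, all-equatorial ketone.

Step 4
Reactants: 8 (2R,3R,4R)-3-ethenyl-2-(hydroxymethyl)-4-(propan-2-yl)cyclohexan-1-one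
Product: 9 (2R,3R,4R)-2-{[(tert-butyldimethylsilyl)oxy]methyl}-3-ethenyl-4-(propan-2-yl)cyclohexan-1-one
Conditions: TBSCl, imidazole, CH2Cl2, 0 °C → rt
Reagents that add atoms: tert-butyldimethylsilyl chloride, CC(C)(C)[Si](C)(C)Cl
Why: Standard silylation of a primary alcohol under weakly basic conditions that avoid retro-aldol or dehydration of the β-hydroxy ketone.

Step 5
Reactants: 9 (2R,3R,4R)-2-{[(tert-butyldimethylsilyl)oxy]methyl}-3-ethenyl-4-(propan-2-yl)cyclohexan-1-one
Product: 10 tert-butyl{[(3S,4R,5R,6R)-5-ethenyl-6-(propan-2-yl)-1-oxaspiro[2.5]octan-4-yl]methoxy}dimethylsilane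
Conditions: Me3S+ I−, n-BuLi, THF, −10 °C; then 9, −10 → 20 °C
Reagents that add atoms: trimethylsulfonium iodide, C[S+](C)C.[I-]
Why: Corey–Chaykovsky epoxidation in which the unstabilised sulfonium methylide adds irreversibly along the axial trajectory of the locked chair, so the new CH2 is axial and the oxygen equatorial, which is the configuration of the tertiary carbinol of the target.

Step 6
Reactants: 10 tert-butyl{[(3S,4R,5R,6R)-5-ethenyl-6-(propan-2-yl)-1-oxaspiro[2.5]octan-4-yl]methoxy}dimethylsilane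
Product: 11 [(3S,4R,5R,6R)-5-ethenyl-6-(propan-2-yl)-1-oxaspiro[2.5]octan-4-yl]methanol
Conditions: n-Bu4NF, THF, 0 °C
Reagents that add atoms: none
Why: Fluoride desilylation is selective for the Si–O bond and leaves the epoxide and the vinyl group untouched.

Step 7
Reactants: 11 [(3S,4R,5R,6R)-5-ethenyl-6-(propan-2-yl)-1-oxaspiro[2.5]octan-4-yl]methanol
Product: 13 (3S,4S,5R,6R)-5-ethenyl-6-(propan-2-yl)-1-oxaspiro[2.5]octane-4-carboxylic acid, via epoxy aldehyde 12 (not isolated)
Conditions: Dess–Martin periodinane, pyridine, CH2Cl2, 0 °C; then NaClO2, NaH2PO4, 2-methyl-2-butene, t-BuOH/H2O, 0 °C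
Reagents that add atoms: sodium chlorite, [Na+].[O-]Cl=O
Why: Dess–Martin then Pinnick oxidation under neutral and buffered conditions takes the primary alcohol to the acid without base-induced opening of the β-epoxy aldehyde, and the equatorial carboxyl keeps its configuration.

Step 8
Reactants: 13 (3S,4S,5R,6R)-5-ethenyl-6-(propan-2-yl)-1-oxaspiro[2.5]octane-4-carboxylic acid; 14 2-methylidenepropane-1,3-diol
Product: 15 2-(hydroxymethyl)prop-2-en-1-yl (3S,4S,5R,6R)-5-ethenyl-6-(propan-2-yl)-1-oxaspiro[2.5]octane-4-carboxylate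
Conditions: 14 (5 equiv), PPh3, diisopropyl azodicarboxylate, THF, 0 °C → rt
Reagents that add atoms: none
Why: Mitsunobu esterification uses the acid as the O-nucleophile toward the activated allylic alcohol, so the hindered epoxy acid is never turned into an acyl electrophile, and excess symmetric diol gives the mono-ester.

Step 9
Reactants: 15 2-(hydroxymethyl)prop-2-en-1-yl (3S,4S,5R,6R)-5-ethenyl-6-(propan-2-yl)-1-oxaspiro[2.5]octane-4-carboxylate
Product: 16 (5aS,6R,9S,9aS)-4-(hydroxymethyl)-6-(propan-2-yl)-3,5a,6,7,8,9a-hexahydro-1H-spiro[[2]benzoxepine-9,2'-oxiran]-1-one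
Conditions: second-generation Grubbs catalyst (5 mol %), toluene (2 mM), 80 °C
Reagents that add atoms: none
Why: Ring-closing metathesis starts at the vinyl group and closes onto the 1,1-disubstituted alkene, helped by the trans-diequatorial tethers on ring A, and the seven-membered ring forces the ring-A carbon cis to the lactone CH2O and trans to the CH2OH that becomes the carboxyl.

Step 10
Reactants: 16 (5aS,6R,9S,9aS)-4-(hydroxymethyl)-6-(propan-2-yl)-3,5a,6,7,8,9a-hexahydro-1H-spiro[[2]benzoxepine-9,2'-oxiran]-1-one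
Product: 17 (5aS,6R,9S,9aS)-1-oxo-6-(propan-2-yl)-3,5a,6,7,8,9a-hexahydro-1H-spiro[[2]benzoxepine-9,2'-oxirane]-4-carbaldehyde
Conditions: MnO2, CH2Cl2, rt
Reagents that add atoms: none
Why: Manganese dioxide oxidation is selective for the allylic alcohol and stops at the enal, which keeps the carboxyl masked during the union.

Step 11
Reactants: 1 3-methylbutanal; 2 but-3-en-2-one
Product: 18 (2S)-5-oxo-2-(propan-2-yl)hexanal
Conditions: (S)-2-[methoxy(diphenyl)methyl]pyrrolidine (5 mol %), ethyl 3,4-dihydroxybenzoate (20 mol %), neat, 4 °C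
Reagents that add atoms: none
Why: The same enamine-catalysed Michael addition as step 1 with the enantiomeric catalyst gives the S aldehyde.

Step 12
Reactants: 18 (2S)-5-oxo-2-(propan-2-yl)hexanal
Product: 19 (4S)-4-(propan-2-yl)cyclohex-2-en-1-one
Conditions: LiOH (0.3 equiv), i-PrOH, 23 °C
Reagents that add atoms: none
Why: Intramolecular aldol condensation as in step 2 closes ring C as its enone.

Step 13
Reactants: 19 (4S)-4-(propan-2-yl)cyclohex-2-en-1-one
Product: 20 (3R,6S)-6-(propan-2-yl)-1-oxaspiro[2.5]oct-4-ene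
Conditions: Me3S+ I−, n-BuLi, THF, −10 °C; then 19, −78 → 0 °C
Reagents that add atoms: trimethylsulfonium iodide, C[S+](C)C.[I-]
Why: Corey–Chaykovsky 1,2-addition to the enone occurs by axial attack on the half-chair with a pseudo-equatorial isopropyl group, putting the epoxide oxygen trans to isopropyl; the minor epimer is removed after step 15.

Step 14
Reactants: 21 prop-2-yn-1-ol
Product: 22 tert-butyldimethyl(prop-2-yn-1-yloxy)silane
Conditions: TBSCl, imidazole, CH2Cl2, 0 °C → rt
Reagents that add atoms: tert-butyldimethylsilyl chloride, CC(C)(C)[Si](C)(C)Cl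
Why: Standard silylation of a primary alcohol.

Step 15
Reactants: 20 (3R,6S)-6-(propan-2-yl)-1-oxaspiro[2.5]oct-4-ene; 22 tert-butyldimethyl(prop-2-yn-1-yloxy)silane
Product: 23 [(3R,4S)-3-{3-[(tert-butyldimethylsilyl)oxy]prop-1-yn-1-yl}-4-(propan-2-yl)cyclohex-1-en-1-yl]methanol
Conditions: Pd2(dba)3 (2.5 mol %), tri(2-furyl)phosphine (10 mol %), CuI (10 mol %), 22 (1.5 equiv), THF, 0 → 23 °C, no added base, slow addition of 20
Reagents that add atoms: none
Why: Proposed new method: zerovalent palladium ionises the vinyl epoxide anti to the C–O bond to a zwitterionic π-allylpalladium alkoxide, this alkoxide deprotonates the CuI-bound alkyne without external base, the copper acetylide passes the alkynyl group to palladium, and reductive elimination at the less substituted allyl terminus from the metal-bearing face gives net anti-SN2' alkynylation, so the alkyne enters cis to isopropyl and opposite to the departed oxygen; the closest known reactions are the palladium-catalysed 1,4-coupling of vinyl epoxides with aryl- and alkenylstannanes or boronic acids (inversion) and the Sonogashira coupling.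

Step 16
Reactants: 23 [(3R,4S)-3-{3-[(tert-butyldimethylsilyl)oxy]prop-1-yn-1-yl}-4-(propan-2-yl)cyclohex-1-en-1-yl]methanol
Product: 24 tert-butyl{[(3R,4S)-3-{3-[(tert-butyldimethylsilyl)oxy]prop-1-yn-1-yl}-4-(propan-2-yl)cyclohex-1-en-1-yl]methoxy}dimethylsilane
Conditions: TBSCl, imidazole, CH2Cl2, 0 °C → rt
Reagents that add atoms: tert-butyldimethylsilyl chloride, CC(C)(C)[Si](C)(C)Cl
Why: Standard silylation of the primary allylic alcohol under conditions too mild to isomerise the skipped enyne.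

Step 17
Reactants: 24 tert-butyl{[(3R,4S)-3-{3-[(tert-butyldimethylsilyl)oxy]prop-1-yn-1-yl}-4-(propan-2-yl)cyclohex-1-en-1-yl]methoxy}dimethylsilane
Product: 25 tributyl[(1E)-3-[(tert-butyldimethylsilyl)oxy]-1-[(1R,6S)-3-{[(tert-butyldimethylsilyl)oxy]methyl}-6-(propan-2-yl)cyclohex-2-en-1-yl]prop-1-en-2-yl]stannane
Conditions: n-Bu3SnH (1.3 equiv), PdCl2(PPh3)2 (3 mol %), THF, 0 °C
Reagents that add atoms: tributyltin hydride, CCCC[SnH](CCCC)CCCC
Why: Palladium-catalysed hydrostannation adds H and Sn syn, with tin on the alkyne carbon next to CH2OTBS (favoured both by the oxygen and by the bulky ring carbon on the other side), which fixes the ring carbon trans to the future carboxyl.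

Step 18
Reactants: 25 tributyl[(1E)-3-[(tert-butyldimethylsilyl)oxy]-1-[(1R,6S)-3-{[(tert-butyldimethylsilyl)oxy]methyl}-6-(propan-2-yl)cyclohex-2-en-1-yl]prop-1-en-2-yl]stannane
Product: 26 tert-butyl{[(2E)-3-[(1R,6S)-3-{[(tert-butyldimethylsilyl)oxy]methyl}-6-(propan-2-yl)cyclohex-2-en-1-yl]-2-iodoprop-2-en-1-yl]oxy}dimethylsilane
Conditions: I2, CH2Cl2, 0 °C
Reagents that add atoms: iodine, II
Why: Iododestannylation is much faster than iodination of the other alkenes and replaces tin with retention of alkene geometry.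

Step 19
Reactants: 26 tert-butyl{[(2E)-3-[(1R,6S)-3-{[(tert-butyldimethylsilyl)oxy]methyl}-6-(propan-2-yl)cyclohex-2-en-1-yl]-2-iodoprop-2-en-1-yl]oxy}dimethylsilane
Product: 27 (2E)-2-{[(tert-butyldimethylsilyl)oxy]methyl}-3-[(1R,6S)-3-{[(tert-butyldimethylsilyl)oxy]methyl}-6-(propan-2-yl)cyclohex-2-en-1-yl]prop-2-enoic acid
Conditions: Pd(OAc)2 (5 mol %), PPh3 (20 mol %), CO (1 atm), H2O (10 equiv), Et3N, DMF, 60 °C; work-up at pH 4
Reagents that add atoms: carbon monoxide, [C-]#[O+]; water, O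
Why: Palladium-catalysed hydroxycarbonylation of the alkenyl iodide (oxidative addition, CO insertion, hydrolysis of the acylpalladium) proceeds with retention of geometry and tolerates silyl ethers.

Step 20
Reactants: 17 (5aS,6R,9S,9aS)-1-oxo-6-(propan-2-yl)-3,5a,6,7,8,9a-hexahydro-1H-spiro[[2]benzoxepine-9,2'-oxirane]-4-carbaldehyde; 27 (2E)-2-{[(tert-butyldimethylsilyl)oxy]methyl}-3-[(1R,6S)-3-{[(tert-butyldimethylsilyl)oxy]methyl}-6-(propan-2-yl)cyclohex-2-en-1-yl]prop-2-enoic acid
Product: 28 [(5aS,6R,9S,9aS)-4-formyl-9-hydroxy-1-oxo-6-(propan-2-yl)-1,3,5a,6,7,8,9,9a-octahydro[2]benzoxepin-9-yl]methyl (2E)-2-{[(tert-butyldimethylsilyl)oxy]methyl}-3-[(1R,6S)-3-{[(tert-butyldimethylsilyl)oxy]methyl}-6-(propan-2-yl)cyclohex-2-en-1-yl]prop-2-enoate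
Conditions: Co(salen)(OAc) [salen = N,N'-bis(3,5-di-tert-butylsalicylidene)cyclohexane-1,2-diaminate, trivalent cobalt] (5 mol %), i-Pr2NEt (0.2 equiv), t-BuOMe, 30 °C
Reagents that add atoms: none
Why: Cobalt-salen-catalysed addition of a carboxylic acid to an epoxide (Jacobsen-type opening) delivers the carboxylate to the CH2 terminus only, so the quaternary C–O bond and its configuration are untouched, and the primary oxygen is never a free hydroxyl that could translactonise.

Step 21
Reactants: 28 the formyl lactone ester named in step 20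
Product: 29 (5aS,6R,9S,9aS)-9-{[((2E)-2-{[(tert-butyldimethylsilyl)oxy]methyl}-3-[(1R,6S)-3-{[(tert-butyldimethylsilyl)oxy]methyl}-6-(propan-2-yl)cyclohex-2-en-1-yl]prop-2-enoyl)oxy]methyl}-9-hydroxy-1-oxo-6-(propan-2-yl)-1,3,5a,6,7,8,9,9a-octahydro[2]benzoxepine-4-carboxylic acid
Conditions: NaClO2, NaH2PO4, 2-methyl-2-butene, t-BuOH/H2O, 0 °C → rt
Reagents that add atoms: sodium chlorite, [Na+].[O-]Cl=O
Why: Pinnick oxidation converts the enal to the acid chemoselectively, with the scavenger protecting the other alkenes and the buffer tolerating lactone, ester, tertiary alcohol and silyl ethers.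

Step 22
Reactants: 29 the bis-silyl acid named in step 21
Product: 30 (5aS,6R,9S,9aS)-9-hydroxy-9-{[((2E)-2-(hydroxymethyl)-3-[(1R,6S)-3-(hydroxymethyl)-6-(propan-2-yl)cyclohex-2-en-1-yl]prop-2-enoyl)oxy]methyl}-1-oxo-6-(propan-2-yl)-1,3,5a,6,7,8,9,9a-octahydro[2]benzoxepine-4-carboxylic acid (target)
Conditions: HF·pyridine, pyridine, THF, 0 °C → rt
Reagents that add atoms: none
Why: Buffered fluoride desilylation frees both primary allylic alcohols without base, so no acyl migration, lactone opening or epimerisation of the doubly allylic centre occurs.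

**Compound list**
1 | 3-methylbutanal | CC(C)CC=O | starting material
2 | but-3-en-2-one | CC(=O)C=C | starting material
3 | (2R)-5-oxo-2-(propan-2-yl)hexanal | CC(C)[C@H](C=O)CCC(C)=O | intermediate
4 | (4R)-4-(propan-2-yl)cyclohex-2-en-1-one | CC(C)[C@H]1CCC(=O)C=C1 | intermediate
5 | vinylmagnesium bromide | C=C[Mg]Br | starting material
6 | formaldehyde | C=O | starting material
7 | bromo{[(3R,4R)-3-ethenyl-4-(propan-2-yl)cyclohex-1-en-1-yl]oxy}magnesium | CC(C)[C@H]1CCC(O[Mg]Br)=C[C@@H]1C=C | intermediate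
8 | (2R,3R,4R)-3-ethenyl-2-(hydroxymethyl)-4-(propan-2-yl)cyclohexan-1-one | CC(C)[C@H]1CCC(=O)[C@@H](CO)[C@@H]1C=C | intermediate
9 | (2R,3R,4R)-2-{[(tert-butyldimethylsilyl)oxy]methyl}-3-ethenyl-4-(propan-2-yl)cyclohexan-1-one | CC(C)[C@H]1CCC(=O)[C@@H](CO[Si](C)(C)C(C)(C)C)[C@@H]1C=C | intermediate
10 | tert-butyl{[(3S,4R,5R,6R)-5-ethenyl-6-(propan-2-yl)-1-oxaspiro[2.5]octan-4-yl]methoxy}dimethylsilane | CC(C)[C@H]1CC[C@@]2(CO2)[C@@H](CO[Si](C)(C)C(C)(C)C)[C@@H]1C=C | intermediate
11 | [(3S,4R,5R,6R)-5-ethenyl-6-(propan-2-yl)-1-oxaspiro[2.5]octan-4-yl]methanol | CC(C)[C@H]1CC[C@@]2(CO2)[C@@H](CO)[C@@H]1C=C | intermediate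
12 | (3S,4S,5R,6R)-5-ethenyl-6-(propan-2-yl)-1-oxaspiro[2.5]octane-4-carbaldehyde | CC(C)[C@H]1CC[C@@]2(CO2)[C@@H](C=O)[C@@H]1C=C | intermediate
13 | (3S,4S,5R,6R)-5-ethenyl-6-(propan-2-yl)-1-oxaspiro[2.5]octane-4-carboxylic acid | CC(C)[C@H]1CC[C@@]2(CO2)[C@@H](C(=O)O)[C@@H]1C=C | intermediate
14 | 2-methylidenepropane-1,3-diol | C=C(CO)CO | starting material
15 | 2-(hydroxymethyl)prop-2-en-1-yl (3S,4S,5R,6R)-5-ethenyl-6-(propan-2-yl)-1-oxaspiro[2.5]octane-4-carboxylate | CC(C)[C@H]1CC[C@@]2(CO2)[C@@H](C(=O)OCC(=C)CO)[C@@H]1C=C | intermediate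
16 | (5aS,6R,9S,9aS)-4-(hydroxymethyl)-6-(propan-2-yl)-3,5a,6,7,8,9a-hexahydro-1H-spiro[[2]benzoxepine-9,2'-oxiran]-1-one | CC(C)[C@H]1CC[C@@]3(CO3)[C@H]2C(=O)OCC(CO)=C[C@H]12 | intermediate
17 | (5aS,6R,9S,9aS)-1-oxo-6-(propan-2-yl)-3,5a,6,7,8,9a-hexahydro-1H-spiro[[2]benzoxepine-9,2'-oxirane]-4-carbaldehyde | CC(C)[C@H]1CC[C@@]3(CO3)[C@H]2C(=O)OCC(C=O)=C[C@H]12 | intermediate
18 | (2S)-5-oxo-2-(propan-2-yl)hexanal | CC(C)[C@@H](C=O)CCC(C)=O | intermediate
19 | (4S)-4-(propan-2-yl)cyclohex-2-en-1-one | CC(C)[C@@H]1CCC(=O)C=C1 | intermediate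
20 | (3R,6S)-6-(propan-2-yl)-1-oxaspiro[2.5]oct-4-ene (epoxide O trans to isopropyl) | CC(C)[C@@H]1CC[C@]2(CO2)C=C1 | intermediate
21 | prop-2-yn-1-ol | C#CCO | starting material
22 | tert-butyldimethyl(prop-2-yn-1-yloxy)silane | C#CCO[Si](C)(C)C(C)(C)C | intermediate
23 | [(3R,4S)-3-{3-[(tert-butyldimethylsilyl)oxy]prop-1-yn-1-yl}-4-(propan-2-yl)cyclohex-1-en-1-yl]methanol (alkynyl cis to isopropyl) | CC(C)(C)[Si](C)(C)OCC#C[C@H]1C=C(CO)CC[C@H]1C(C)C | intermediate
24 | tert-butyl{[(3R,4S)-3-{3-[(tert-butyldimethylsilyl)oxy]prop-1-yn-1-yl}-4-(propan-2-yl)cyclohex-1-en-1-yl]methoxy}dimethylsilane | CC(C)(C)[Si](C)(C)OCC#C[C@H]1C=C(CO[Si](C)(C)C(C)(C)C)CC[C@H]1C(C)C | intermediate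
25 | tributyl[(1E)-3-[(tert-butyldimethylsilyl)oxy]-1-[(1R,6S)-3-{[(tert-butyldimethylsilyl)oxy]methyl}-6-(propan-2-yl)cyclohex-2-en-1-yl]prop-1-en-2-yl]stannane | CCCC[Sn](CCCC)(CCCC)/C(=C/[C@H]1C=C(CO[Si](C)(C)C(C)(C)C)CC[C@H]1C(C)C)CO[Si](C)(C)C(C)(C)C | intermediate
26 | tert-butyl{[(2E)-3-[(1R,6S)-3-{[(tert-butyldimethylsilyl)oxy]methyl}-6-(propan-2-yl)cyclohex-2-en-1-yl]-2-iodoprop-2-en-1-yl]oxy}dimethylsilane | I/C(=C/[C@H]1C=C(CO[Si](C)(C)C(C)(C)C)CC[C@H]1C(C)C)CO[Si](C)(C)C(C)(C)C | intermediate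
27 | (2E)-2-{[(tert-butyldimethylsilyl)oxy]methyl}-3-[(1R,6S)-3-{[(tert-butyldimethylsilyl)oxy]methyl}-6-(propan-2-yl)cyclohex-2-en-1-yl]prop-2-enoic acid | OC(=O)/C(=C/[C@H]1C=C(CO[Si](C)(C)C(C)(C)C)CC[C@H]1C(C)C)CO[Si](C)(C)C(C)(C)C | intermediate
28 | [(5aS,6R,9S,9aS)-4-formyl-9-hydroxy-1-oxo-6-(propan-2-yl)-1,3,5a,6,7,8,9,9a-octahydro[2]benzoxepin-9-yl]methyl (2E)-2-{[(tert-butyldimethylsilyl)oxy]methyl}-3-[(1R,6S)-3-{[(tert-butyldimethylsilyl)oxy]methyl}-6-(propan-2-yl)cyclohex-2-en-1-yl]prop-2-enoate | CC(C)[C@H]1CC[C@@](O)(COC(=O)/C(=C/[C@H]2C=C(CO[Si](C)(C)C(C)(C)C)CC[C@H]2C(C)C)CO[Si](C)(C)C(C)(C)C)[C@H]2C(=O)OCC(C=O)=C[C@H]12 | intermediate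
29 | 4-carboxylic acid corresponding to 28 (full name in step 21) | CC(C)[C@H]1CC[C@@](O)(COC(=O)/C(=C/[C@H]2C=C(CO[Si](C)(C)C(C)(C)C)CC[C@H]2C(C)C)CO[Si](C)(C)C(C)(C)C)[C@H]2C(=O)OCC(C(=O)O)=C[C@H]12 | intermediate
30 | (5aS,6R,9S,9aS)-9-hydroxy-9-{[((2E)-2-(hydroxymethyl)-3-[(1R,6S)-3-(hydroxymethyl)-6-(propan-2-yl)cyclohex-2-en-1-yl]prop-2-enoyl)oxy]methyl}-1-oxo-6-(propan-2-yl)-1,3,5a,6,7,8,9,9a-octahydro[2]benzoxepine-4-carboxylic acid | CC(C)[C@H]1CC[C@@](O)(COC(=O)/C(=C/[C@H]2C=C(CO)CC[C@H]2C(C)C)CO)[C@H]2C(=O)OCC(C(=O)O)=C[C@H]12 | target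

**Step count and risks**

Total steps: 22. Longest linear sequence: 13 (steps 1–10, then 20–22). The right-hand branch is steps 11–13 and 15–19, with step 14 as a side branch.

Step 15 (the proposed alkynylation). Risks are β-hydride loss from the π-allyl intermediate to a dienol or aldehyde, slow alkynyl transfer next to the cis isopropyl group, and an outer-sphere acetylide attack that would give the wrong epimer. The fallback is known chemistry and replaces in-flask C–H metalation by a stoichiometric organotin cross-coupling. It sets out from 22 and 20. Deprotonation of 22 (n-BuLi, THF, −78 °C) and quench with n-Bu3SnCl gives tributyl{3-[(tert-butyldimethylsilyl)oxy]prop-1-yn-1-yl}stannane F1. F1 is coupled with 20 under the established neutral Stille conditions for vinyl epoxides (PdCl2(MeCN)2, DMF/H2O, rt), which give 1,4-adducts with inversion by direct Sn-to-Pd transfer. Hydrolysis of the tin alkoxide on work-up brings the route back at 23.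

Step 9 (ring-closing metathesis to the seven-membered lactone). The ester must adopt its less favoured conformation to cyclise, and the vinyl group is flanked by two ring substituents, so oligomers may dominate. The fallback closes the same ring by a carbonyl addition and sets out from 13. Mitsunobu esterification of 13 with 2-bromoprop-2-en-1-ol (PPh3, diisopropyl azodicarboxylate) gives 2-bromoprop-2-en-1-yl (3S,4S,5R,6R)-5-ethenyl-6-(propan-2-yl)-1-oxaspiro[2.5]octane-4-carboxylate F2. Selective ozonolysis of the electron-richer vinyl group (O3, CH2Cl2, −78 °C, indicator dye; Me2S) gives 2-bromoprop-2-en-1-yl (3S,4S,5R,6R)-5-formyl-6-(propan-2-yl)-1-oxaspiro[2.5]octane-4-carboxylate F3. Intramolecular Nozaki–Hiyama–Kishi reaction (CrCl2, NiCl2 cat., DMF, high dilution) gives the 5-hydroxy-4-methylidene lactone F4 (ring-A centres as in 16, carbinol epimers). A rhenium-catalysed 1,3-transposition of the allylic alcohol (Ph3SiOReO3 cat., Et2O, rt) moves the hydroxyl to the primary position and the alkene into the ring, returning the route at 16.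

Step 20 (fragment union by epoxide opening). The neopentyl-like CH2 of a 2,2-disubstituted epoxide may react slowly, and the Lewis acid could trigger rearrangement at the tertiary carbon or attack on the enal/allylic lactone. The fallback moves the union to a robust earlier intermediate and finishes ring B afterwards; it sets out from 11 and 27. Heating 11 with the caesium salt of 27 (Cs2CO3, DMF, 70 °C) gives the hydroxy ester F5 (primary CH2OH on ring A still free, vinyl intact). Dess–Martin then Pinnick oxidation gives the acid F6. Mitsunobu esterification with 14 gives the 2-(hydroxymethyl)allyl ester F7. Ring-closing metathesis (second-generation Grubbs catalyst) gives the lactone allylic alcohol F8, and MnO2 oxidation returns the route at 28.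

**Further compounds**
F1 | step 15 | tributyl{3-[(tert-butyldimethylsilyl)oxy]prop-1-yn-1-yl}stannane | CCCC[Sn](CCCC)(CCCC)C#CCO[Si](C)(C)C(C)(C)C
F2 | step 9 | 2-bromoprop-2-en-1-yl (3S,4S,5R,6R)-5-ethenyl-6-(propan-2-yl)-1-oxaspiro[2.5]octane-4-carboxylate | CC(C)[C@H]1CC[C@@]2(CO2)[C@@H](C(=O)OCC(Br)=C)[C@@H]1C=C
F3 | step 9 | 2-bromoprop-2-en-1-yl (3S,4S,5R,6R)-5-formyl-6-(propan-2-yl)-1-oxaspiro[2.5]octane-4-carboxylate | CC(C)[C@H]1CC[C@@]2(CO2)[C@@H](C(=O)OCC(Br)=C)[C@@H]1C=O
F4 | step 9 | 5-hydroxy-4-methylidene-6-(propan-2-yl)octahydro-1H-spiro[[2]benzoxepine-9,2'-oxiran]-1-one, ring-A centres as in 16, carbinol epimers | CC(C)[C@H]1CC[C@@]3(CO3)[C@H]2C(=O)OCC(=C)C(O)[C@H]12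
F5 | step 20 | [(1S,2R,3R,4R)-3-ethenyl-1-hydroxy-2-(hydroxymethyl)-4-(propan-2-yl)cyclohexyl]methyl ester of acid 27 | CC(C)[C@H]1CC[C@@](O)(COC(=O)/C(=C/[C@H]2C=C(CO[Si](C)(C)C(C)(C)C)CC[C@H]2C(C)C)CO[Si](C)(C)C(C)(C)C)[C@@H](CO)[C@@H]1C=C
F6 | step 20 | carboxylic acid from oxidation of the ring-A CH2OH of F5 | CC(C)[C@H]1CC[C@@](O)(COC(=O)/C(=C/[C@H]2C=C(CO[Si](C)(C)C(C)(C)C)CC[C@H]2C(C)C)CO[Si](C)(C)C(C)(C)C)[C@@H](C(=O)O)[C@@H]1C=C
F7 | step 20 | 2-(hydroxymethyl)prop-2-en-1-yl ester of F6 | CC(C)[C@H]1CC[C@@](O)(COC(=O)/C(=C/[C@H]2C=C(CO[Si](C)(C)C(C)(C)C)CC[C@H]2C(C)C)CO[Si](C)(C)C(C)(C)C)[C@@H](C(=O)OCC(=C)CO)[C@@H]1C=C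
F8 | step 20 | 4-(hydroxymethyl) analogue of 28 (allylic alcohol in place of the formyl group) | CC(C)[C@H]1CC[C@@](O)(COC(=O)/C(=C/[C@H]2C=C(CO[Si](C)(C)C(C)(C)C)CC[C@H]2C(C)C)CO[Si](C)(C)C(C)(C)C)[C@H]2C(=O)OCC(CO)=C[C@H]12
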